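**Retrosynthetic overview**
1. Target 20 ⇐ allyl ester 19 ⇐ ring enone 18: the C-2 carbinol comes from a catalyst-controlled reduction, and the acid is unmasked last.
2. 18 ⇐ bridged keto-lactone 15: the C-14 carboxyl and C-9 oxygen travel as a γ-lactone, opened and acylated once the carbocycle exists.
3. 15 ⇐ acyclic chloride / silyl dienol ether 14: the 11-membered ring is closed at C-1–C-11, the bond of the farnesyl-to-humulyl cyclisation, by capture of a tertiary C-11 cation at C-1.
4. 14 ⇐ alkylidene lactone 10 ⇐ phosphono lactone 9 + keto-aldehyde 3 (olefination; then C-15 methylenation and HCl addition at C-11).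
5. 9 ⇐ epoxide 7 + phosphonoacetate 8; 7 ⇐ (S)-epichlorohydrin 4 + Grignard 5. Ring order: γ-lactone first (step 3), carbocycle second (step 7), lactone opened in step 8.

Assumption: the target is treated as a humulane (positions C-1 to C-15 in farnesane numbering) whose ring arises in nature by C-1–C-11 closure of a farnesyl cation, with C-14 and the C-9 oxygen joined as a γ-lactone before hydrolysis and acylation.

**Route**

Step 1
Reactants: 1 1-methylcyclopentene
Product: 3 5-oxohexanal, via ozonide 2 (not isolated)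
Conditions: O3, CH2Cl2, −78 °C; then Me2S, −78 °C → rt
Reagents that add atoms: ozone, [O-][O+]=O
Why: Criegee ozonolysis with reductive work-up cleaves the only C=C to the keto-aldehyde that supplies C-1 to C-6; no stereocentre is formed.

Step 2
Reactants: 4 (S)-epichlorohydrin; 5 isopropenylmagnesium bromide
Product: 7 (2S)-2-(2-methylprop-2-en-1-yl)oxirane, via chlorohydrin 6 (not isolated)
Conditions: CuI (10 mol %), THF, −40 → 0 °C; then 3 M aq NaOH, rt
Reagents that add atoms: none
Why: CuI-catalysed Grignard opening of the epoxide at its CH2 carbon (not displacement of chloride) and intramolecular Williamson ring closure move the epoxide without touching the C–O stereocentre, which becomes C-9 with the target configuration.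

Step 3
Reactants: 7 (2S)-2-(2-methylprop-2-en-1-yl)oxirane; 8 triethyl phosphonoacetate
Product: 9 diethyl [(5S)-5-(2-methylprop-2-en-1-yl)-2-oxooxolan-3-yl]phosphonate (C-3 epimers)
Conditions: NaH (1.05 equiv), toluene, 0 → 100 °C (sealed); aq HCl
Reagents that add atoms: none
Why: the phosphonoacetate carbanion opens the terminal epoxide at CH2 (SN2) and the alkoxide lactonises with loss of ethanol (epoxide alkylation–lactonisation); C-9 is untouched and the phosphonate-bearing centre is destroyed in step 4.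

Step 4
Reactants: 9 diethyl [(5S)-5-(2-methylprop-2-en-1-yl)-2-oxooxolan-3-yl]phosphonate; 3 5-oxohexanal
Product: 10 (3E,5S)-5-(2-methylprop-2-en-1-yl)-3-(5-oxohexylidene)oxolan-2-one
Conditions: LiCl (1.2 equiv), DBU (1.05 equiv), MeCN, 0 °C → rt
Reagents that add atoms: none
Why: Horner–Wadsworth–Emmons olefination (Masamune–Roush conditions) is selective for the aldehyde over the methyl ketone and favours the (E)-alkylidene lactone (chain trans to C=O; minor Z isomer removed), which is the C-6=C-7 geometry of the target.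

Step 5
Reactants: 10 (3E,5S)-5-(2-methylprop-2-en-1-yl)-3-(5-oxohexylidene)oxolan-2-one
Product: 11 (3E,5S)-3-(4-methylidene-5-oxohexylidene)-5-(2-methylprop-2-en-1-yl)oxolan-2-one
Conditions: (CH2O)n (3 equiv), i-Pr2NH2+ CF3CO2− (1 equiv), CF3CO2H (10 mol %), THF, 65 °C
Reagents that add atoms: formaldehyde (as paraformaldehyde), C=O
Why: Mannich-type α-methylenation through the more substituted enol installs C-15 on the internal α-carbon (C-3) and leaves a ketone that can enolise only toward the C-1 methyl group; no stereocentre.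

Step 6
Reactants: 11 (3E,5S)-3-(4-methylidene-5-oxohexylidene)-5-(2-methylprop-2-en-1-yl)oxolan-2-one
Product: 14 (3E,5R)-3-{5-[(tert-butyldimethylsilyl)oxy]-4-methylidenehex-5-en-1-ylidene}-5-(2-chloro-2-methylpropyl)oxolan-2-one, via dichloride 12 (not isolated), via chloro enone 13 (not isolated)
Conditions: HCl (g), CH2Cl2, −40 → 0 °C; evaporate; Et3N (5 equiv), CH2Cl2, 0 °C; then TBSOTf (2 equiv), −78 → 0 °C
Reagents that add atoms: hydrogen chloride, Cl; tert-butyldimethylsilyl trifluoromethanesulfonate, CC(C)(C)[Si](C)(C)OS(=O)(=O)C(F)(F)F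
Why: Markovnikov hydrochlorination gives the tertiary C-11 chloride, HCl that also adds to the enone is expelled again by Et3N (E1cB), and soft enolisation of the methyl ketone gives the 2-silyloxy-1,3-diene; the stereocentre is untouched (its descriptor changes only because of the new chlorine).

Step 7
Reactants: 14 (3E,5R)-3-{5-[(tert-butyldimethylsilyl)oxy]-4-methylidenehex-5-en-1-ylidene}-5-(2-chloro-2-methylpropyl)oxolan-2-one
Product: 15 (1E,10S)-8,8-dimethyl-5-methylidene-11-oxabicyclo[8.2.1]tridec-1-ene-6,12-dione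
Conditions: InBr3 (20 mol %), 2,6-di-tert-butyl-4-methylpyridine (30 mol %), CH2Cl2, 0 °C → rt, 14 added over 12 h (final 1 mM)
Reagents that add atoms: none
Why: Proposed new method: an intramolecular, 11-membered-ring version of the Lewis-acid-promoted α-tert-alkylation of silyl enol ethers with tertiary alkyl chlorides (Reetz alkylation, SN1); InBr3 ionises the C-11 chloride reversibly, the tertiary cation is captured at C-1 by the silyl dienol ether (the only π-nucleophile, since the alkylidene lactone is electron-poor and is not activated by the weak catalytic Lewis acid), and irreversible silyl transfer to chloride releases the enone, so the C-1–C-11 bond and the quaternary carbon are made head-to-tail as in the humulyl cyclisation; the lactone holds C-7 to C-9 rigid, its (E)-alkylidene arm points the chain toward C-10, its carbonyl cannot trap the cation (the acyloxonium ion would sit at a bridgehead), chloride return and slow addition suppress oligomers, and no stereocentre is formed or touched.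

Step 8
Reactants: 15 (1E,10S)-8,8-dimethyl-5-methylidene-11-oxabicyclo[8.2.1]tridec-1-ene-6,12-dione
Product: 18 prop-2-en-1-yl (1E,10S)-8,8-dimethyl-5-methylidene-10-[(3-methylbutanoyl)oxy]-6-oxocycloundec-1-ene-1-carboxylate, via lithium carboxylate 16 (not isolated), via hydroxy ester 17 (not isolated)
Conditions: LiOH·H2O (1.1 equiv), THF/H2O 4:1, 0 °C; evaporate; allyl bromide (3 equiv), DMF, rt; then (i-PrCH2CO)2O (2 equiv), Et3N (4 equiv), DMAP (0.2 equiv), 0 °C → rt
Reagents that add atoms: lithium hydroxide, [Li+].[OH-]; allyl bromide, C=CCBr; 3-methylbutanoic anhydride, CC(C)CC(=O)OC(=O)CC(C)C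
Why: lactone saponification (acyl–oxygen cleavage, C-9 retained), carboxylate O-alkylation and DMAP-catalysed acylation are telescoped so the lactonisation-prone γ-hydroxy ester is never isolated; any hydroxide adduct of the enone ends as a β-acyloxy ketone that Et3N eliminates back to the methylene ketone (E1cB).

Step 9
Reactants: 18 prop-2-en-1-yl (1E,10S)-8,8-dimethyl-5-methylidene-10-[(3-methylbutanoyl)oxy]-6-oxocycloundec-1-ene-1-carboxylate
Product: 19 prop-2-en-1-yl (1E,6S,10S)-6-hydroxy-8,8-dimethyl-5-methylidene-10-[(3-methylbutanoyl)oxy]cycloundec-1-ene-1-carboxylate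
Conditions: (R)-2-methyl-CBS-oxazaborolidine (0.5 equiv), catecholborane (2 equiv), toluene, −78 °C; MeOH, then aq NaHCO3
Reagents that add atoms: none
Why: Corey–Bakshi–Shibata reduction: catalyst-controlled 1,2-hydride delivery, with the α-branched alkenyl group as the large and the CH2 group as the small substituent, gives the (6S)-allylic alcohol (C-2) with the (R)-catalyst; catecholborane at −78 °C spares esters and alkenes.

Step 10
Reactants: 19 prop-2-en-1-yl (1E,6S,10S)-6-hydroxy-8,8-dimethyl-5-methylidene-10-[(3-methylbutanoyl)oxy]cycloundec-1-ene-1-carboxylate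
Product: 20 (1E,6S,10S)-6-hydroxy-8,8-dimethyl-5-methylidene-10-[(3-methylbutanoyl)oxy]cycloundec-1-ene-1-carboxylic acid
Conditions: Pd(PPh3)4 (5 mol %), morpholine (3 equiv), THF, rt; aq citric acid
Reagents that add atoms: none
Why: Tsuji–Trost-type deallylation: zerovalent palladium ionises only the allyl ester and morpholine traps the allyl group, leaving the isovalerate, the free allylic alcohol and both stereocentres untouched.

**Compound list**
1 | 1-methylcyclopentene | CC1=CCCC1 | starting material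
2 | 1-methyl-6,7,8-trioxabicyclo[3.2.1]octane (ozonide, racemic) | CC12CCCC(OO1)O2 | intermediate
3 | 5-oxohexanal | CC(=O)CCCC=O | intermediate
4 | (S)-epichlorohydrin, (2S)-2-(chloromethyl)oxirane | ClC[C@@H]1CO1 | starting material
5 | isopropenylmagnesium bromide | CC(=C)[Mg]Br | starting material
6 | (2S)-1-chloro-4-methylpent-4-en-2-ol | ClC[C@@H](O)CC(C)=C | intermediate
7 | (2S)-2-(2-methylprop-2-en-1-yl)oxirane | C=C(C)C[C@H]1CO1 | intermediate
8 | triethyl phosphonoacetate | CCOC(=O)CP(=O)(OCC)OCC | starting material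
9 | diethyl [(5S)-5-(2-methylprop-2-en-1-yl)-2-oxooxolan-3-yl]phosphonate (C-3 epimers) | C=C(C)C[C@H]1CC(P(=O)(OCC)OCC)C(=O)O1 | intermediate
10 | (3E,5S)-5-(2-methylprop-2-en-1-yl)-3-(5-oxohexylidene)oxolan-2-one | C=C(C)C[C@H]1C/C(=C\CCCC(C)=O)C(=O)O1 | intermediate
11 | (3E,5S)-3-(4-methylidene-5-oxohexylidene)-5-(2-methylprop-2-en-1-yl)oxolan-2-one | C=C(C)C[C@H]1C/C(=C\CCC(=C)C(C)=O)C(=O)O1 | intermediate
12 | (3E,5R)-3-[4-(chloromethyl)-5-oxohexylidene]-5-(2-chloro-2-methylpropyl)oxolan-2-one (epimers at the chloromethyl-bearing carbon) | CC(C)(Cl)C[C@H]1C/C(=C\CCC(CCl)C(C)=O)C(=O)O1 | intermediate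
13 | (3E,5R)-5-(2-chloro-2-methylpropyl)-3-(4-methylidene-5-oxohexylidene)oxolan-2-one | CC(C)(Cl)C[C@H]1C/C(=C\CCC(=C)C(C)=O)C(=O)O1 | intermediate
14 | (3E,5R)-3-{5-[(tert-butyldimethylsilyl)oxy]-4-methylidenehex-5-en-1-ylidene}-5-(2-chloro-2-methylpropyl)oxolan-2-one | CC(C)(Cl)C[C@H]1C/C(=C\CCC(=C)C(=C)O[Si](C)(C)C(C)(C)C)C(=O)O1 | intermediate
15 | (1E,10S)-8,8-dimethyl-5-methylidene-11-oxabicyclo[8.2.1]tridec-1-ene-6,12-dione (11-membered carbocycle bridged by the γ-lactone) | C=C1CC/C=C2\C[C@H](CC(C)(C)CC1=O)OC2=O | intermediate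
16 | lithium (1E,10S)-10-hydroxy-8,8-dimethyl-5-methylidene-6-oxocycloundec-1-ene-1-carboxylate | C=C1CC/C=C(/C(=O)[O-])C[C@@H](O)CC(C)(C)CC1=O.[Li+] | intermediate
17 | prop-2-en-1-yl (1E,10S)-10-hydroxy-8,8-dimethyl-5-methylidene-6-oxocycloundec-1-ene-1-carboxylate | C=C1CC/C=C(/C(=O)OCC=C)C[C@@H](O)CC(C)(C)CC1=O | intermediate
18 | prop-2-en-1-yl (1E,10S)-8,8-dimethyl-5-methylidene-10-[(3-methylbutanoyl)oxy]-6-oxocycloundec-1-ene-1-carboxylate | C=C1CC/C=C(/C(=O)OCC=C)C[C@@H](OC(=O)CC(C)C)CC(C)(C)CC1=O | intermediate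
19 | prop-2-en-1-yl (1E,6S,10S)-6-hydroxy-8,8-dimethyl-5-methylidene-10-[(3-methylbutanoyl)oxy]cycloundec-1-ene-1-carboxylate | C=C1CC/C=C(/C(=O)OCC=C)C[C@@H](OC(=O)CC(C)C)CC(C)(C)C[C@@H]1O | intermediate
20 | (1E,6S,10S)-6-hydroxy-8,8-dimethyl-5-methylidene-10-[(3-methylbutanoyl)oxy]cycloundec-1-ene-1-carboxylic acid | C=C1CC/C=C(/C(=O)O)C[C@@H](OC(=O)CC(C)C)CC(C)(C)C[C@@H]1O | target

**Totals**
Total step count: 10 (steps 6 and 8 are telescoped one-pot sequences).
Longest linear sequence: 9 steps (4 → 20, steps 2–10); step 1 is the only side branch.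

**Steps most likely to fail, with fallbacks**

Step 7 (macrocyclisation). This SN1 closure has no precedent at this ring size. The cation may instead lose a proton, oligomerise, or outlive the silyl enol ether, which traces of acid destroy. The fallback sets out from 9 and returns at 15. It makes the C-1–C-11 bond intermolecularly, where the tert-alkylation is established, and closes the ring at C-6=C-7 by an intramolecular Horner–Wadsworth–Emmons reaction. HCl (CH2Cl2, 0 °C) converts 9 into diethyl [(5R)-5-(2-chloro-2-methylpropyl)-2-oxooxolan-3-yl]phosphonate F1. Commercial hept-6-en-2-one (CC(=O)CCCC=C) is methylenated as in step 5 to 3-methylidenehept-6-en-2-one F2 and silylated (TBSOTf, Et3N) to tert-butyl(dimethyl)[(3-methylidenehepta-1,6-dien-2-yl)oxy]silane F3. F1 and F3 are coupled with TiCl4 (CH2Cl2, −45 °C) to diethyl [(5S)-5-(2,2-dimethyl-5-methylidene-4-oxonon-8-en-1-yl)-2-oxooxolan-3-yl]phosphonate F4. OsO4 (cat.), NaIO4 and 2,6-lutidine cleave only the electron-rich terminal vinyl group, giving diethyl [(5S)-5-(2,2-dimethyl-5-methylidene-4,8-dioxooctyl)-2-oxooxolan-3-yl]phosphonate F5. LiCl and DBU in MeCN at 1 mM then close the ring to 15.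

Step 8 (lactone opening beside the enone). Hydroxide may add to the α-methylene ketone or cause loss of formaldehyde, and the γ-hydroxy ester may relactonise. The fallback sets out from 15 and returns at 19. It reduces the ketone first, so that no Michael acceptor is present when the lactone is opened. (R)-2-Methyl-CBS-oxazaborolidine and catecholborane reduce 15 to (1E,6S,10S)-6-hydroxy-8,8-dimethyl-5-methylidene-11-oxabicyclo[8.2.1]tridec-1-en-12-one F6. TESOTf and 2,6-lutidine give (1E,6S,10S)-8,8-dimethyl-5-methylidene-6-[(triethylsilyl)oxy]-11-oxabicyclo[8.2.1]tridec-1-en-12-one F7. LiOH, then allyl bromide, then 3-methylbutanoic anhydride (as in step 8) lead through lithium (1E,6S,10S)-10-hydroxy-8,8-dimethyl-5-methylidene-6-[(triethylsilyl)oxy]cycloundec-1-ene-1-carboxylate F8 and prop-2-en-1-yl (1E,6S,10S)-10-hydroxy-8,8-dimethyl-5-methylidene-6-[(triethylsilyl)oxy]cycloundec-1-ene-1-carboxylate F9 to prop-2-en-1-yl (1E,6S,10S)-8,8-dimethyl-5-methylidene-10-[(3-methylbutanoyl)oxy]-6-[(triethylsilyl)oxy]cycloundec-1-ene-1-carboxylate F10. HF·pyridine removes the silyl group to give 19.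

Step 9 (C-2 reduction). The neopentyl-type CH2 group and the ring conformation may override the usual large/small assignment and give the wrong face. The fallback sets out from 18 and returns at 19. It uses substrate control followed by stereochemical correction instead of catalyst control. NaBH4 with CeCl3·7H2O (MeOH, −78 °C; Luche reduction) gives separable C-6 epimers. The unwanted prop-2-en-1-yl (1E,6R,10S)-6-hydroxy-8,8-dimethyl-5-methylidene-10-[(3-methylbutanoyl)oxy]cycloundec-1-ene-1-carboxylate F11 is inverted by a Mitsunobu reaction (PPh3, DIAD, HCO2H) to prop-2-en-1-yl (1E,6S,10S)-6-(formyloxy)-8,8-dimethyl-5-methylidene-10-[(3-methylbutanoyl)oxy]cycloundec-1-ene-1-carboxylate F12. The formyl group alone is then removed with KHCO3 in MeOH at 0 °C to give 19.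

**Further compounds**
F1 | step 7 | diethyl [(5R)-5-(2-chloro-2-methylpropyl)-2-oxooxolan-3-yl]phosphonate | CC(C)(Cl)C[C@H]1CC(P(=O)(OCC)OCC)C(=O)O1
F2 | step 7 | 3-methylidenehept-6-en-2-one | CC(=O)C(=C)CCC=C
F3 | step 7 | tert-butyl(dimethyl)[(3-methylidenehepta-1,6-dien-2-yl)oxy]silane | C=C(O[Si](C)(C)C(C)(C)C)C(=C)CCC=C
F4 | step 7 | diethyl [(5S)-5-(2,2-dimethyl-5-methylidene-4-oxonon-8-en-1-yl)-2-oxooxolan-3-yl]phosphonate | C=CCCC(=C)C(=O)CC(C)(C)C[C@H]1CC(P(=O)(OCC)OCC)C(=O)O1
F5 | step 7 | diethyl [(5S)-5-(2,2-dimethyl-5-methylidene-4,8-dioxooctyl)-2-oxooxolan-3-yl]phosphonate | O=CCCC(=C)C(=O)CC(C)(C)C[C@H]1CC(P(=O)(OCC)OCC)C(=O)O1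
F6 | step 8 | (1E,6S,10S)-6-hydroxy-8,8-dimethyl-5-methylidene-11-oxabicyclo[8.2.1]tridec-1-en-12-one | C=C1CC/C=C2\C[C@H](CC(C)(C)C[C@@H]1O)OC2=O
F7 | step 8 | (1E,6S,10S)-8,8-dimethyl-5-methylidene-6-[(triethylsilyl)oxy]-11-oxabicyclo[8.2.1]tridec-1-en-12-one | C=C1CC/C=C2\C[C@H](CC(C)(C)C[C@@H]1O[Si](CC)(CC)CC)OC2=O
F8 | step 8 | lithium (1E,6S,10S)-10-hydroxy-8,8-dimethyl-5-methylidene-6-[(triethylsilyl)oxy]cycloundec-1-ene-1-carboxylate | C=C1CC/C=C(/C(=O)[O-])C[C@@H](O)CC(C)(C)C[C@@H]1O[Si](CC)(CC)CC.[Li+]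
F9 | step 8 | prop-2-en-1-yl (1E,6S,10S)-10-hydroxy-8,8-dimethyl-5-methylidene-6-[(triethylsilyl)oxy]cycloundec-1-ene-1-carboxylate | C=C1CC/C=C(/C(=O)OCC=C)C[C@@H](O)CC(C)(C)C[C@@H]1O[Si](CC)(CC)CC
F10 | step 8 | prop-2-en-1-yl (1E,6S,10S)-8,8-dimethyl-5-methylidene-10-[(3-methylbutanoyl)oxy]-6-[(triethylsilyl)oxy]cycloundec-1-ene-1-carboxylate | C=C1CC/C=C(/C(=O)OCC=C)C[C@@H](OC(=O)CC(C)C)CC(C)(C)C[C@@H]1O[Si](CC)(CC)CC
F11 | step 9 | prop-2-en-1-yl (1E,6R,10S)-6-hydroxy-8,8-dimethyl-5-methylidene-10-[(3-methylbutanoyl)oxy]cycloundec-1-ene-1-carboxylate | C=C1CC/C=C(/C(=O)OCC=C)C[C@@H](OC(=O)CC(C)C)CC(C)(C)C[C@H]1O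
F12 | step 9 | prop-2-en-1-yl (1E,6S,10S)-6-(formyloxy)-8,8-dimethyl-5-methylidene-10-[(3-methylbutanoyl)oxy]cycloundec-1-ene-1-carboxylate | C=C1CC/C=C(/C(=O)OCC=C)C[C@@H](OC(=O)CC(C)C)CC(C)(C)C[C@@H]1OC=O
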